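## The problem

Target 23 is a drimane joined through C11 to a 2-methoxy-1,4-benzoquinone. Drimane numbering is used throughout: ring A is C1–C5 and C10 with the gem-dimethyl group on C4, ring B is C5–C10, C12 is the methyl on C8, and C11 is the exocyclic carbon that carries chlorine and the oxygenated six-membered ring. The carbocycles are trans-fused at C5–C10, C10 is quaternary, and the C8 methyl lies on the same face as the C10 methyl (5S,8S,10S); this is 1,3-diaxial in a chair ring B and cannot be expected from equilibration. C9=C11 is a tetrasubstituted E alkene with chlorine on the C8 side and the aryl-derived ring on the C10 side. C5 can control C10 because the two are neighbours, but C8 lies across sp2 C9 from C10 and is poorly controlled by the ring; C8 and C10 together decide from which side a substituent reaches C11. The methoxyquinone tolerates neither bases, nucleophiles nor reductants and must appear last, and the α-aryl vinyl chloride survives neither dissolving metals nor hydrogenation, so all reductions must be finished before chlorine is attached. The enabling feature is that C5 and C10 are adjacent ring-A carbons with trans ring-B arms: with C1 as a carbonyl they are the β- and α-carbons of 2,4,4-trimethylcyclohex-2-en-1-one, which can accept one arm as a nucleophile and the other as an electrophile.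

## Retrosynthesis

**Quinone to phenol.** No skeletal bond is cut: 23 is taken back to phenol 22, whose para position is free, and 22 to its isopropyl ether 21. Oxidising last keeps the quinone away from every base and organometallic of the route; oxidative demethylation of a dimethoxyarene with (NH4)2Ce(NO3)6 would expose the electron-rich chloroalkene to a strong one-electron oxidant. The forward steps need cleavage of an isopropyl aryl ether beside a methyl aryl ether and para-selective oxidation of a 2,6-disubstituted phenol.

**C11–Cl.** Chlorine is removed to enol triflate 20 and this to aryl ketone 18. Direct deoxychlorination of 18 would pass through an α-chlorobenzyl cation that loses the C9 proton with its coplanar aryl group on the less hindered C8 side, which is the wrong geometry. Metal-catalysed exchange would only copy whatever geometry the triflate has. Ionisation of 20 to a linear vinyl cation erases the geometry and lets the approach of chloride decide. The forward reaction must ionise cleanly and capture chloride from the C8 side.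

**C8–C9, ring B.** Ketone 18 is opened to keto mesylate 16, the enolate carbon C9 being the nucleophile and C8 the electrophile. Closing the same bond by aldol condensation onto a C8 methyl ketone would leave C8 sp2 in a tetrasubstituted alkene whose aroyl group is twisted out of conjugation by C10 and C12. Hydrogen could then reach C8 only by hydrogenation of a very hindered alkene, and a second aldol mode (C7 onto C11) would compete. The alkylation instead brings C8 in with its hydrogen attached and its configuration bought, and only one ketone is enolisable. The forward reaction must be a clean SN2 displacement with inversion at a secondary centre.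

**Oxidation-level adjustments.** Mesylate 16 comes from alcohol 15. Alcohol 15 comes from alkene 13 by cleaving the exocyclic methylene to the C11 ketone and removing the acetal. Alkene 13 comes from ketone 11 by deleting the C1 carbonyl. The C1 oxygen must go before the C11 ketone exists, because a C1/C11 1,4-diketone would condense with hydrazine and aldolise to a cyclopentenone. These steps need a Wolff–Kishner reduction at a ketone next to a quaternary carbon and an alkene cleavage that spares an electron-rich arene.

**C5–C6 and C9–C10, the key cut.** Ketone 11 falls into enone 9, Grignard reagent 8 (C6, C7, C8, C12) and allylic bromide 4 (C9, C11 and the arene). Both ring-B arms are joined to ring A in one flask, C5 and C10 are set together, and the three pieces are small. The forward reaction must add to the face of C5 chosen by a chiral ligand and alkylate the resulting enolate anti to the new chain at a fully substituted carbon.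

**Fragments.** Bromide 4 comes from acetophenone 1 through ether 2 and styrene 3. Reagent 8 comes from (R)-butane-1,3-diol 5 through bromo alcohol 6 and acetal 7; the R configuration is the one that becomes 8S after inversion.

## Roads not taken

**Alternative 1:** The cut runs through C4–C5, C9–C10 and a temporary O–C8 bond, from chroman A2 back to the open-chain 2-farnesyl-6-methoxyphenol A1.
- Forward step: a squalene–hopene cyclase variant protonates the terminal alkene, folds the chain chair–chair, closes rings A and B, and the phenol oxygen traps the C8 cation.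
- Merits: one step from an achiral precursor sets the trans fusion and every ring stereocentre. In economy this is clearly better than the chosen plan, which needs eleven steps to reach a bicyclic intermediate.
- Weak points: A2 holds C8 as a tertiary aryl ether and C11 as CH2. The target needs H on C8 with the methyl β, a C9=C11 alkene and chlorine on C11. Replacing the C8–O bond by C8–H goes through a C8 radical or cation and gives up the configuration the enzyme set. C11 must then be oxidised next to an electron-rich phenol, after which the ketone-to-chloroalkene problem is still there. The protein must also accept the ortho-methoxyphenol and is not a catalogue reagent.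
- Comparison: the chosen plan sets against the shorter skeleton synthesis that C8 arrives with its hydrogen, C11 arrives as a ketone, and everything is done with purchasable reagents.

**Alternative 2:** The cut opens C5–C10 and C8–C9 of A4 back to the acyclic (E,E)-diene tethered to a 1-aryl-1-chloroallene, A3.
- Forward step: on heating, the diene C5=C6–C7=C8 adds across C9=C10 on the allene face anti to the aryl group. The axial chirality passes into C5, C8 and C10 and into the geometry of the chloroalkene.
- Merits: the hardest element of the target, the E chloroalkene with the C8 methyl syn to the C10 methyl, comes straight from the cycloaddition. Only hydrogenation of C6=C7, desilylation and oxidation remain. In this respect the road is better than the chosen plan, which needs a vinyl cation step for the same result.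
- Weak points: it needs a single enantiomer of a trisubstituted aryl chloroallene. Such allenes racemise by ionisation to the aryl-stabilised propargyl/allenyl cation, more so at the temperature needed for a diene terminus next to quaternary C4. Trans versus cis fusion in unactivated 1,7,9-decatriene cycloadditions is seldom high.
- Comparison: the chosen plan sets against the shorter endgame that C5 and C10 come from a known catalytic reaction type, C8 from a stereospecific displacement, and no configurationally fragile intermediate is carried.

**Alternative 3:** The cut is at C9–C11 and C11–aryl of enone A7, giving enol triflate A5, carbon monoxide and boronic acid A6.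
- Forward step: zerovalent palladium formed from Pd(OAc)2 and PPh3 inserts into C9–OTf, takes up CO, and the acyl palladium couples with A6.
- Merits: very convergent; C11 arrives at the ketone level, and C5 and C10 are fixed before the arene is attached. This is at least as good as the chosen plan in step count to the full carbon skeleton.
- Weak points: oxidative addition and acyl transfer occur at a carbon flanked by quaternary C10 and the C8 methyl, and direct non-carbonylative coupling competes. More seriously, A7 is the twisted tetrasubstituted aroyl alkene that the chosen plan avoids: hydride conjugate reduction has no conjugation to act on, dissolving metals would reduce the aryl ketone, and hydrogenation must force a hindered alkene while choosing the α face. A5 also needs its own enantioselective synthesis.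
- Comparison: the chosen plan pays with a longer sequence but sets C8 by inversion of a bought stereocentre and never passes through A7.

Key step: step 7

Assumption: L is O,O′-(1,1′-binaphthalene-2,2′-diyl) N,N-bis(1-phenylethyl)phosphoramidite, and the antipode that sends the alkyl group to the Si face of C3 of enone 9 is used; which antipode this is must be fixed by a trial run.

## Route

Step 1
Reactants: 1 1-(2-hydroxy-3-methoxyphenyl)ethan-1-one
Product: 2 1-[3-methoxy-2-(propan-2-yloxy)phenyl]ethan-1-one
Conditions: 2-bromopropane, K2CO3, DMF, 60 °C
Reagents that add atoms: 2-bromopropane, CC(C)Br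
Why: Williamson ether synthesis; the hydrogen-bonded phenol needs carbonate in DMF and warming. Isopropyl is chosen because BCl3 later removes it beside the methyl ether.

Step 2
Reactants: 2 1-[3-methoxy-2-(propan-2-yloxy)phenyl]ethan-1-one
Product: 3 1-methoxy-2-(propan-2-yloxy)-3-(prop-1-en-2-yl)benzene
Conditions: Ph3PCH3Br, KOt-Bu, THF, 0 °C to reflux
Reagents that add atoms: methyltriphenylphosphonium bromide, C[P+](c1ccccc1)(c1ccccc1)c1ccccc1.[Br-]
Why: Wittig methylenation of an aryl methyl ketone with the non-stabilised ylide; the ortho alkoxy group slows the addition, hence the reflux.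

Step 3
Reactants: 3 1-methoxy-2-(propan-2-yloxy)-3-(prop-1-en-2-yl)benzene
Product: 4 1-(3-bromoprop-1-en-2-yl)-3-methoxy-2-(propan-2-yloxy)benzene
Conditions: NBS, TsOH·H2O (cat.), THF, reflux
Reagents that add atoms: N-bromosuccinimide, O=C1CCC(=O)N1Br
Why: Acid-catalysed electrophilic allylic bromination of an α-methylstyrene: bromonium ion, tertiary benzylic cation, loss of a methyl proton. The alkene should be attacked faster than the ring.

Step 4
Reactants: 5 (3R)-butane-1,3-diol
Product: 6 (2R)-4-bromobutan-2-ol
Conditions: CBr4, PPh3, CH2Cl2, 0 °C
Reagents that add atoms: tetrabromomethane, BrC(Br)(Br)Br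
Why: Appel reaction; the primary hydroxyl forms the alkoxyphosphonium ion much faster than the secondary one, and the stereocentre is not touched.

Step 5
Reactants: 6 (2R)-4-bromobutan-2-ol
Product: 7 (3R)-1-bromo-3-(methoxymethoxy)butane
Conditions: MOMCl, i-Pr2NEt, CH2Cl2, 0 °C to rt
Reagents that add atoms: chloromethyl methyl ether, COCCl
Why: Acetal protection through the oxocarbenium ion of the chloro ether; the group survives the Grignard reagent, hot KOH and ozone and is removed by mild acid.

Step 6
Reactants: 7 (3R)-1-bromo-3-(methoxymethoxy)butane
Product: 8 [(3R)-3-(methoxymethoxy)butyl]magnesium bromide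
Conditions: Mg, Et2O, reflux
Reagents that add atoms: magnesium, [Mg]
Why: Insertion of magnesium into the primary C–Br bond; a γ-alkoxy Grignard reagent is stable because alkoxide is not lost by 1,3-elimination.

Step 7
Reactants: 9 2,4,4-trimethylcyclohex-2-en-1-one; 8 [(3R)-3-(methoxymethoxy)butyl]magnesium bromide; 4 1-(3-bromoprop-1-en-2-yl)-3-methoxy-2-(propan-2-yloxy)benzene
Product: 11 (2R,3S)-3-[(3R)-3-(methoxymethoxy)butyl]-2-{2-[3-methoxy-2-(propan-2-yloxy)phenyl]prop-2-en-1-yl}-2,4,4-trimethylcyclohexan-1-one, via magnesium enolate 10 (not isolated)
Conditions: Cu(OTf)2 (5 mol %), L (10 mol %), Et2O, −30 °C, slow addition of 8; then DMPU, 4, −30 °C to rt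
Reagents that add atoms: none
Why: Cu(OTf)2 is reduced by the Grignard reagent to a monovalent copper–phosphoramidite complex, which takes the alkyl group from magnesium, binds the enone as a π-complex and adds oxidatively at C5 (enone C3); reductive elimination from the trivalent copper intermediate forms C5–C6 and leaves bromomagnesium enolate 10. The closest known reaction type is the copper-catalysed asymmetric conjugate addition of Grignard reagents to 2-methylcyclohex-2-enone with alkylation of the magnesium enolate by allylic or benzylic halides in the same flask. No ring is closed in this step. C5 is set by the ligand, which must deliver the alkyl group to the Si face of enone C3, the face that leaves H-5 α. C10 is set by the substrate: the new C5 chain lies pseudoaxial beside the C10 methyl to avoid allylic 1,2-strain and bromide 4 enters on the opposite face, so the two ring-B arms become trans and the C10 methyl cis to the C6 arm. The step needs 1,4- over 1,2-addition (copper catalysis, slow addition of 8), a single enolate regioisomer (only the C1–C10 enolate can arise), C- over O-alkylation (covalent magnesium enolate, soft allylic bromide, DMPU for reactivity) and is indifferent to SN2 versus SN2′ attack because the 2-arylallyl unit is symmetric about C11. The remote R centre of 8 turns any addition to the wrong face into a diastereomer that can be removed at 11 or later.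

Step 8
Reactants: 11 (2R,3S)-3-[(3R)-3-(methoxymethoxy)butyl]-2-{2-[3-methoxy-2-(propan-2-yloxy)phenyl]prop-2-en-1-yl}-2,4,4-trimethylcyclohexan-1-one
Product: 13 1-methoxy-3-{3-[(1R,2S)-2-[(3R)-3-(methoxymethoxy)butyl]-1,3,3-trimethylcyclohexyl]prop-1-en-2-yl}-2-(propan-2-yloxy)benzene, via hydrazone 12 (not isolated)
Conditions: N2H4·H2O, KOH, diethylene glycol, 130 °C, then 200 °C with removal of water, under N2
Reagents that add atoms: hydrazine, NN (its nitrogen is held in 12 and leaves as N2; none remains in 13)
Why: Wolff–Kishner reduction in the Huang-Minlon form: hydrazone formation, then base-induced loss of N2. Acetal, aryl ethers and the 1,1-disubstituted alkene are base-stable, and neither stereocentre is enolisable.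

Step 9
Reactants: 13 1-methoxy-3-{3-[(1R,2S)-2-[(3R)-3-(methoxymethoxy)butyl]-1,3,3-trimethylcyclohexyl]prop-1-en-2-yl}-2-(propan-2-yloxy)benzene
Product: 15 2-{(1R,2S)-2-[(3R)-3-hydroxybutyl]-1,3,3-trimethylcyclohexyl}-1-[3-methoxy-2-(propan-2-yloxy)phenyl]ethan-1-one, via aryl ketone 14 (not isolated)
Conditions: O3, CH2Cl2/MeOH, −78 °C, stopped at the indicator end point; Me2S; then HCl, MeOH, 50 °C
Reagents that add atoms: ozone, O=[O+][O-]
Why: Ozonolysis of the styrene-type methylene (Criegee mechanism, reductive work-up) gives the C11 ketone; the alkene is far more reactive than the dialkoxyarene if ozone is not used in excess. Acid-catalysed acetal exchange with methanol then frees the C8 hydroxyl.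

Step 10
Reactants: 15 2-{(1R,2S)-2-[(3R)-3-hydroxybutyl]-1,3,3-trimethylcyclohexyl}-1-[3-methoxy-2-(propan-2-yloxy)phenyl]ethan-1-one
Product: 16 (2R)-4-[(1S,2R)-2-{2-[3-methoxy-2-(propan-2-yloxy)phenyl]-2-oxoethyl}-2,6,6-trimethylcyclohexyl]butan-2-yl methanesulfonate
Conditions: MsCl, Et3N, CH2Cl2, 0 °C
Reagents that add atoms: methanesulfonyl chloride, CS(=O)(=O)Cl
Why: Sulfonylation of the secondary alcohol with retention at C8; Et3N does not enolise the aryl ketone.

Step 11
Reactants: 16 (2R)-4-[(1S,2R)-2-{2-[3-methoxy-2-(propan-2-yloxy)phenyl]-2-oxoethyl}-2,6,6-trimethylcyclohexyl]butan-2-yl methanesulfonate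
Product: 18 [3-methoxy-2-(propan-2-yloxy)phenyl][(2S,4aS,8aS)-2,5,5,8a-tetramethyldecahydronaphthalen-1-yl]methanone (both C9 epimers), via potassium enolate 17 (not isolated)
Conditions: KOt-Bu, THF, 0 to 40 °C, high dilution
Reagents that add atoms: potassium tert-butoxide, CC(C)(C)[O-].[K+] (its potassium is held in 17 and leaves as the methanesulfonate)
Why: Intramolecular C-alkylation of the only possible enolate (6-exo-tet) closes ring B by forming C8–C9. Backside displacement inverts C8 from R to S, placing its methyl β, syn to the C10 methyl; the C9 configuration is erased in step 12.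

Step 12
Reactants: 18 [3-methoxy-2-(propan-2-yloxy)phenyl][(2S,4aS,8aS)-2,5,5,8a-tetramethyldecahydronaphthalen-1-yl]methanone
Product: 20 [3-methoxy-2-(propan-2-yloxy)phenyl][(2S,4aS,8aS)-2,5,5,8a-tetramethyloctahydronaphthalen-1(2H)-ylidene]methyl trifluoromethanesulfonate (E/Z mixture), via potassium enolate 19 (not isolated)
Conditions: KN(SiMe3)2, THF, −78 to 0 °C; PhNTf2; chromatography on Et3N-washed silica
Reagents that add atoms: N-phenylbis(trifluoromethanesulfonimide), O=S(=O)(N(c1ccccc1)S(=O)(=O)C(F)(F)F)C(F)(F)F; potassium bis(trimethylsilyl)amide, C[Si](C)(C)[N-][Si](C)(C)C.[K+] (its potassium is held in 19 only)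
Why: Deprotonation at C9, the only α-hydrogen of the ketone, and O-sulfonylation of the enolate. The geometry of the triflate does not matter because both isomers give the same cation in step 13.

Step 13
Reactants: 20 [3-methoxy-2-(propan-2-yloxy)phenyl][(2S,4aS,8aS)-2,5,5,8a-tetramethyloctahydronaphthalen-1(2H)-ylidene]methyl trifluoromethanesulfonate
Product: 21 1-{(E)-chloro[(2S,4aS,8aS)-2,5,5,8a-tetramethyloctahydronaphthalen-1(2H)-ylidene]methyl}-3-methoxy-2-(propan-2-yloxy)benzene
Conditions: n-Bu4NCl (excess), 2,6-di-tert-butyl-4-methylpyridine, (CF3)2CHOH/CH2Cl2, 40 °C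
Reagents that add atoms: tetrabutylammonium chloride, CCCC[N+](CCCC)(CCCC)CCCC.[Cl-]
Why: Proposed new method: the triflate, with an ortho-alkoxy donor on its α-aryl group and a strained tetrasubstituted alkene, is expected to ionise in the strongly ionising, poorly nucleophilic solvent to a linear vinyl cation at C11 whose aryl ring stands perpendicular to the plane of C8, C9 and C10; chloride must approach within that plane and meets only the equatorial hydrogen of C8 on one side but the C1 methylene on the other, so it should bond on the C8 side and give the E alkene, both isomers of 20 converging and internal return only regenerating 20. The closest known reaction type is the solvolytic substitution of α-(alkoxyaryl)vinyl sulfonates and halides through vinyl cations with capture by halide ion, together with the hydrochlorination of arylalkynes through the same kind of cation.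

Step 14
Reactants: 21 1-{(E)-chloro[(2S,4aS,8aS)-2,5,5,8a-tetramethyloctahydronaphthalen-1(2H)-ylidene]methyl}-3-methoxy-2-(propan-2-yloxy)benzene
Product: 22 2-{(E)-chloro[(2S,4aS,8aS)-2,5,5,8a-tetramethyloctahydronaphthalen-1(2H)-ylidene]methyl}-6-methoxyphenol
Conditions: BCl3, CH2Cl2, −78 to 0 °C; H2O
Reagents that add atoms: none
Why: Lewis-acid cleavage of the isopropyl aryl ether: the secondary alkyl group leaves as 2-chloropropane from the boron-complexed oxygen at a temperature at which the methyl ether stays. Should the vinyl chloride ionise transiently, chloride would return on the same side.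

Step 15
Reactants: 22 2-{(E)-chloro[(2S,4aS,8aS)-2,5,5,8a-tetramethyloctahydronaphthalen-1(2H)-ylidene]methyl}-6-methoxyphenol
Product: 23 2-{(E)-chloro[(2S,4aS,8aS)-2,5,5,8a-tetramethyloctahydronaphthalen-1(2H)-ylidene]methyl}-6-methoxycyclohexa-2,5-diene-1,4-dione
Conditions: (KO3S)2NO, KH2PO4, acetone/H2O, rt
Reagents that add atoms: potassium nitrosodisulfonate, [O]N(S(=O)(=O)[O-])S(=O)(=O)[O-].[K+].[K+]
Why: Teuber oxidation: one equivalent of the nitroxyl radical makes the phenoxyl radical, a second adds at the free para carbon, and loss of the imidodisulfonate gives the para-quinone. Both ortho positions are blocked and the neutral buffered medium spares the chloroalkene.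

## Compound list

1 | 1-(2-hydroxy-3-methoxyphenyl)ethan-1-one | CC(=O)c1cccc(OC)c1O | starting material
2 | 1-[3-methoxy-2-(propan-2-yloxy)phenyl]ethan-1-one | CC(=O)c1cccc(OC)c1OC(C)C | intermediate
3 | 1-methoxy-2-(propan-2-yloxy)-3-(prop-1-en-2-yl)benzene | C=C(C)c1cccc(OC)c1OC(C)C | intermediate
4 | 1-(3-bromoprop-1-en-2-yl)-3-methoxy-2-(propan-2-yloxy)benzene | C=C(CBr)c1cccc(OC)c1OC(C)C | intermediate
5 | (3R)-butane-1,3-diol | C[C@@H](O)CCO | starting material
6 | (2R)-4-bromobutan-2-ol | C[C@@H](O)CCBr | intermediate
7 | (3R)-1-bromo-3-(methoxymethoxy)butane | C[C@@H](OCOC)CCBr | intermediate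
8 | [(3R)-3-(methoxymethoxy)butyl]magnesium bromide | C[C@@H](OCOC)CC[Mg]Br | intermediate
9 | 2,4,4-trimethylcyclohex-2-en-1-one | CC1=CC(C)(C)CCC1=O | starting material
10 | bromomagnesium (3S)-3-[(3R)-3-(methoxymethoxy)butyl]-2,4,4-trimethylcyclohex-1-en-1-olate | C[C@@H](OCOC)CC[C@H]1C(C)(C)CCC(O[Mg]Br)=C1C | intermediate
11 | (2R,3S)-3-[(3R)-3-(methoxymethoxy)butyl]-2-{2-[3-methoxy-2-(propan-2-yloxy)phenyl]prop-2-en-1-yl}-2,4,4-trimethylcyclohexan-1-one | C[C@@H](OCOC)CC[C@H]1C(C)(C)CCC(=O)[C@]1(C)CC(=C)c1cccc(OC)c1OC(C)C | intermediate
12 | hydrazone of 11 (C1=N–NH2, 2R,3S) | C[C@@H](OCOC)CC[C@H]1C(C)(C)CCC(=NN)[C@]1(C)CC(=C)c1cccc(OC)c1OC(C)C | intermediate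
13 | 1-methoxy-3-{3-[(1R,2S)-2-[(3R)-3-(methoxymethoxy)butyl]-1,3,3-trimethylcyclohexyl]prop-1-en-2-yl}-2-(propan-2-yloxy)benzene | C[C@@H](OCOC)CC[C@H]1C(C)(C)CCC[C@]1(C)CC(=C)c1cccc(OC)c1OC(C)C | intermediate
14 | 2-{(1R,2S)-2-[(3R)-3-(methoxymethoxy)butyl]-1,3,3-trimethylcyclohexyl}-1-[3-methoxy-2-(propan-2-yloxy)phenyl]ethan-1-one | C[C@@H](OCOC)CC[C@H]1C(C)(C)CCC[C@]1(C)CC(=O)c1cccc(OC)c1OC(C)C | intermediate
15 | 2-{(1R,2S)-2-[(3R)-3-hydroxybutyl]-1,3,3-trimethylcyclohexyl}-1-[3-methoxy-2-(propan-2-yloxy)phenyl]ethan-1-one | C[C@@H](O)CC[C@H]1C(C)(C)CCC[C@]1(C)CC(=O)c1cccc(OC)c1OC(C)C | intermediate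
16 | (2R)-4-[(1S,2R)-2-{2-[3-methoxy-2-(propan-2-yloxy)phenyl]-2-oxoethyl}-2,6,6-trimethylcyclohexyl]butan-2-yl methanesulfonate | C[C@@H](OS(C)(=O)=O)CC[C@H]1C(C)(C)CCC[C@]1(C)CC(=O)c1cccc(OC)c1OC(C)C | intermediate
17 | potassium (Z)-enolate of 16 (C9=C11–O–K) | C[C@@H](OS(C)(=O)=O)CC[C@H]1C(C)(C)CCC[C@]1(C)/C=C(\[O-])c1cccc(OC)c1OC(C)C.[K+] | intermediate
18 | [3-methoxy-2-(propan-2-yloxy)phenyl][(2S,4aS,8aS)-2,5,5,8a-tetramethyldecahydronaphthalen-1-yl]methanone (8β-methyl; C9 either way) | CC(C)Oc1c(OC)cccc1C(=O)C1[C@@H](C)CC[C@H]2C(C)(C)CCC[C@]12C | intermediate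
19 | potassium enolate of 18 (C9=C11–O–K, either geometry) | CC(C)Oc1c(OC)cccc1C([O-])=C1[C@@H](C)CC[C@H]2C(C)(C)CCC[C@]12C.[K+] | intermediate
20 | [3-methoxy-2-(propan-2-yloxy)phenyl][(2S,4aS,8aS)-2,5,5,8a-tetramethyloctahydronaphthalen-1(2H)-ylidene]methyl trifluoromethanesulfonate (E and Z) | CC(C)Oc1c(OC)cccc1C(OS(=O)(=O)C(F)(F)F)=C1[C@@H](C)CC[C@H]2C(C)(C)CCC[C@]12C | intermediate
21 | 1-{(E)-chloro[(2S,4aS,8aS)-2,5,5,8a-tetramethyloctahydronaphthalen-1(2H)-ylidene]methyl}-3-methoxy-2-(propan-2-yloxy)benzene | CC(C)Oc1c(OC)cccc1/C(Cl)=C1/[C@@H](C)CC[C@H]2C(C)(C)CCC[C@]12C | intermediate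
22 | 2-{(E)-chloro[(2S,4aS,8aS)-2,5,5,8a-tetramethyloctahydronaphthalen-1(2H)-ylidene]methyl}-6-methoxyphenol | COc1cccc(/C(Cl)=C2/[C@@H](C)CC[C@H]3C(C)(C)CCC[C@]23C)c1O | intermediate
23 | 2-{(E)-chloro[(2S,4aS,8aS)-2,5,5,8a-tetramethyloctahydronaphthalen-1(2H)-ylidene]methyl}-6-methoxycyclohexa-2,5-diene-1,4-dione (CNP0249629.1) | COC1=CC(=O)C=C(/C(Cl)=C2/[C@@H](C)CC[C@H]3C(C)(C)CCC[C@]23C)C1=O | target

## Step count and least certain steps

Total: 15 steps. Longest linear sequence: 12 steps (steps 1–3 then 7–15, or equally steps 4–6 then 7–15).

**Step 13 (chloride capture).**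
- What may go wrong: hydride transfer from the isopropoxy methine to the cationic C11; capture of the cation by solvent instead of chloride; chloride approaching from both sides if ring B leaves the chair with the C8 methyl axial.
- Fallback, known chemistry: sets out from triflate 20. Its two geometric isomers are separated, and the isomer with the triflate on the C8 side undergoes nickel-catalysed triflate-to-chloride exchange (Ni(cod)2 as the zerovalent nickel source, LiCl, DMA/THF, rt). Oxidative addition and reductive elimination keep the alkene geometry, and the route is rejoined at chloride 21. No new compound is made (F0). This fallback serves only as far as step 12 delivers that triflate isomer.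

**Step 7 (key step).**
- What may go wrong: slow conjugate addition at C5 beside quaternary C4 with competing 1,2-addition; erosion of enantioface control by uncatalysed background addition or by the acetal oxygens binding magnesium; sluggish alkylation of the magnesium enolate at fully substituted C10, with proton transfer and alkylation at C2.
- Fallback: sets out from enone 9 and reagent 8. The same copper-catalysed addition is run with Me3SiCl, which accelerates the addition and gives the trimethylsilyl enol ether F1, isolated without aqueous acid. MeLi in THF at 0 °C converts it into the lithium enolate F2, which is alkylated with bromide 4 in THF/HMPA at −78 to 0 °C. The route is rejoined at ketone 11.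

**Step 11 (ring B closure).**
- What may go wrong: elimination of the secondary mesylate, and slow ring closure because the enolate carbon is neopentyl and the C8 methyl must enter syn to the C10 methyl.
- Fallback: sets out from alcohol 15. Dess–Martin oxidation gives the diketone F3. KOH in MeOH at reflux closes ring B by aldol condensation of C9 onto the C8 carbonyl, giving the tetrasubstituted aroyl alkene F4. Hydrogenation with [Ir(cod)(PCy3)(py)]PF6 under H2 pressure in CH2Cl2, expected on the α face opposite the C10 methyl, returns to ketone 18. This trades the displacement for a demanding hydrogenation and is the second choice for that reason.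

**Step 12 (enol triflate).**
- What may go wrong: incomplete deprotonation at C9, which lies between C10 and C8 and must align with a hindered aryl ketone.
- Fallback: sets out from ketone 18. Tf2O with 2,6-di-tert-butyl-4-methylpyridine in CH2Cl2 triflylates the carbonyl oxygen first, and the C9 proton is then lost from the cation, so no enolate is needed. The route is rejoined at triflate 20; no new compound (F0).

**Step 8 (Wolff–Kishner).**
- What may go wrong: incomplete hydrazone formation at the ketone beside quaternary C10, and partial cleavage of the aryl methyl ether by hot hydroxide.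
- Fallback: sets out from ketone 11. LiAlH4 in THF gives the C1 alcohol F5 (either epimer). NaH, CS2 and MeI give the S-methyl xanthate F6. Bu3SnH with AIBN in toluene at 110 °C removes it (Barton–McCombie deoxygenation); the only cyclisation open to the C1 radical is a slow 5-endo closure onto the styrene. The route is rejoined at 13.

## Further compounds

F0 | step 13 | none | none
F1 | step 7 | {[(3S)-3-[(3R)-3-(methoxymethoxy)butyl]-2,4,4-trimethylcyclohex-1-en-1-yl]oxy}trimethylsilane | C[C@@H](OCOC)CC[C@H]1C(C)(C)CCC(O[Si](C)(C)C)=C1C
F2 | step 7 | lithium (3S)-3-[(3R)-3-(methoxymethoxy)butyl]-2,4,4-trimethylcyclohex-1-en-1-olate | C[C@@H](OCOC)CC[C@H]1C(C)(C)CCC(O[Li])=C1C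
F3 | step 11 | 4-[(1S,2R)-2-{2-[3-methoxy-2-(propan-2-yloxy)phenyl]-2-oxoethyl}-2,6,6-trimethylcyclohexyl]butan-2-one | CC(=O)CC[C@H]1C(C)(C)CCC[C@]1(C)CC(=O)c1cccc(OC)c1OC(C)C
F4 | step 11 | [3-methoxy-2-(propan-2-yloxy)phenyl][(4aS,8aS)-2,5,5,8a-tetramethyl-3,4,4a,5,6,7,8,8a-octahydronaphthalen-1-yl]methanone | CC1=C(C(=O)c2cccc(OC)c2OC(C)C)[C@@]2(C)CCCC(C)(C)[C@@H]2CC1
F0 | step 12 | none | none
F5 | step 8 | (2R,3S)-3-[(3R)-3-(methoxymethoxy)butyl]-2-{2-[3-methoxy-2-(propan-2-yloxy)phenyl]prop-2-en-1-yl}-2,4,4-trimethylcyclohexan-1-ol (C1 either way) | C[C@@H](OCOC)CC[C@H]1C(C)(C)CCC(O)[C@]1(C)CC(=C)c1cccc(OC)c1OC(C)C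
F6 | step 8 | O-{(2R,3S)-3-[(3R)-3-(methoxymethoxy)butyl]-2-{2-[3-methoxy-2-(propan-2-yloxy)phenyl]prop-2-en-1-yl}-2,4,4-trimethylcyclohexyl} S-methyl carbonodithioate | C[C@@H](OCOC)CC[C@H]1C(C)(C)CCC(OC(=S)SC)[C@]1(C)CC(=C)c1cccc(OC)c1OC(C)C
A1 | alternative 1 | 2-[(2E,6E)-3,7,11-trimethyldodeca-2,6,10-trien-1-yl]-6-methoxyphenol | COc1cccc(C/C=C(C)/CC/C=C(C)/CCC=C(C)C)c1O
A2 | alternative 1 | tetracyclic chroman with the temporary O–C8 bond | COc1cccc2C[C@H]3[C@@](C)(CC[C@H]4C(C)(C)CCC[C@]34C)Oc12
A3 | alternative 2 | single enantiomer of the (E,E)-diene-tethered 1-aryl-1-chloroallene, triisopropylsilyl ether | C/C=C/C=C/C(C)(C)CCCC(C)=[C@@]=C(Cl)c1cccc(OC)c1O[Si](C(C)C)(C(C)C)C(C)C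
A4 | alternative 2 | trans-fused chloroalkene with C6=C7 unsaturation, triisopropylsilyl ether | COc1cccc(/C(Cl)=C2/[C@@H](C)C=C[C@H]3C(C)(C)CCC[C@]23C)c1O[Si](C(C)C)(C(C)C)C(C)C
A5 | alternative 3 | (4aS,8aS)-2,5,5,8a-tetramethyl-3,4,4a,5,6,7,8,8a-octahydronaphthalen-1-yl trifluoromethanesulfonate | CC1=C(OS(=O)(=O)C(F)(F)F)[C@@]2(C)CCCC(C)(C)[C@@H]2CC1
A6 | alternative 3 | [3-methoxy-2-(methoxymethoxy)phenyl]boronic acid | COCOc1c(OC)cccc1B(O)O
A7 | alternative 3 | [3-methoxy-2-(methoxymethoxy)phenyl][(4aS,8aS)-2,5,5,8a-tetramethyl-3,4,4a,5,6,7,8,8a-octahydronaphthalen-1-yl]methanone | CC1=C(C(=O)c2cccc(OC)c2OCOC)[C@@]2(C)CCCC(C)(C)[C@@H]2CC1
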